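The earlier runs and the new flask were computed on assumed constants; the scatter is artificial.

The substrate sheds its leaving ligand to give the intermediate, partner captures the intermediate as target, and target may fall out as crystals, which are counted with it.

| flask | substrate | partner | remark | time |
|---|---|---|---|---|
| autumn | 24 mM | 1.5 equiv | run made earlier |  |
| summer | 24 mM | 9.5 equiv | run made earlier |  |
| noon | 17 mM | 2.5 equiv | run made earlier |  |
| beta | 8.0 mM | 1.20 equiv |  | 30 h |
| gamma | 6.0 mM | 1.70 equiv |  | 30 h |
| alpha | 50 mM | 5.00 equiv |  | 30 h |
| zeta | 24 mM | 2.50 equiv |  | 30 h |
| epsilon | 8.0 mM | 7.50 equiv |  | 30 h |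

| run | time / h | target / % |
|---|---|---|
| autumn | 1.33 | 5.3 |
| autumn | 4.00 | 11.7 |
| autumn | 8.00 | 21.5 |
| autumn | 10.0 | 21.2 |
| autumn | 15.0 | 25.7 |
| summer | 1.33 | 16.2 |
| summer | 4.00 | 30.6 |
| summer | 8.00 | 45.5 |
| summer | 10.0 | 51.7 |
| summer | 15.0 | 62.1 |
| noon | 1.33 | 7.8 |
| noon | 4.00 | 15.4 |
| noon | 8.00 | 23.0 |
| noon | 10.0 | 28.0 |
| noon | 15.0 | 35.0 |

(readings scatter by 1 percentage point)

- target is meant together with its crystals
- solid, in amounts per volume of the solution: crystals
- the numbers in the tables scatter with a standard deviation of 1 percentage point
- steps under discussion: crystals <-> target; substrate <-> intermediate + leaving ligand; partner + intermediate -> target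

* all flasks from highest to lowest amount of target, in percent of the substrate charged, at 30 h (beta / gamma / alpha / zeta / epsilon)
* the same order at 5.0 d (beta / gamma / alpha / zeta / epsilon)
* the amount of target, in percent of the substrate charged of the flask you put first, at 30 h
* the amount of target, in percent of the substrate charged of the flask you put last, at 30 h

I followed one molecule of intermediate. At each fork it goes back with leaving ligand or on with partner, and if going back is the likelier, its chance of going on runs as c_partner over c_leaving ligand. Leaving ligand appears along with target, so with x the fraction of charged substrate present as target and e the equivalents of partner, the substrate concentration cancels, the rate runs as e/x, and x squared grows as e times the time. At 15.0 h the autumn run gives x squared over e·t of 0.00294 /h, the summer run 0.00271 /h and the noon run 0.00327 /h, although e differs by a factor of 6.33. Their mean, 0.00297 /h, is my capture constant, x squared over e·t. It ranks the flasks by e and gives beta 32.7% at 30 h. For epsilon it gives 81.7%, but I distrust that figure, since the law treats substrate as unspent.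

The forecast gave epsilon > alpha > zeta > gamma > beta at 30 h and epsilon > alpha > zeta > gamma > beta at 5.0 d, with 71% first and 33% last, on the ground that “percent conversion depends on equivalents of partner, not on substrate concentration”. For epsilon my figure stands higher than the forecast's.

The flasks gave epsilon > alpha > zeta > gamma > beta at 30 h and epsilon > alpha > zeta > gamma > beta at 5.0 d, with 70.3% first and 29.5% last. In beta, crystals held 22.2% at 30.0 h, and the low solubility of target made no difference to its total.

    crystals ⇌ target, rate k1*(cs1 - [target]) while solid is left; crystals form when [target] > cs1 (solubility = 0.580 mM, k = 0.00314 /s)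
    substrate ⇌ intermediate + leaving ligand (K = 2.05 × 10⁻⁴ M, k = 9.43 × 10⁻⁵ /s)
    partner + intermediate → target (k = 0.00427 /M/s)

In beta at 3.03 h, intermediate fell back 16 times as fast as it went on, and capture by partner was then the rate-limiting step. At 30 h, beta's own capture constant reads 0.00241 /h, against 0.00297 /h from the earlier runs. For the same flask with 3.00 equiv of partner, the capture constant gives 51.7%, and that flask stood at 48.8%.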